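Readings and results come from a simulation for substances that don't exist; noise was put on by code.

The amounts came first: the flask held 0.40 M of substrate and no dissolved coupling partner, a smaller charge than in either earlier run, so I asked how many such charges the gas could feed in the time allowed.

| flask | substrate | gas | remark | time |
|---|---|---|---|---|
| south-east | 0.56 M | 95 mM (held) | run made earlier |  |
| west | 0.88 M | 95 mM (held) | run made earlier |  |
| flask | 0.40 M | 95 mM (held) |  | 1.0 h |

- south-east (time / min: target / %, isomer of the product / %): 5.00: 26.6, 4.9; 10.0: 51.8, 21.3; 15.0: 65.3, 34.2; 30.0: 60.6, 41.0; 60.0: 59.8, 40.8
- west (time / min: target / %, isomer of the product / %): 5.00: 18.2, 2.8; 15.0: 55.4, 23.9; 30.0: 60.3, 40.5; 40.0: 60.9, 40.1; 60.0: 59.5, 40.2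

(readings scatter by 1 percentage point)

* which holds at 1.0 h: what has brought the reaction to rest, or that it has not come to rest (all of the substrate has reacted / it is still moving / forward and back rates have come level)
* how much target there is at 1.0 h, in percent of the substrate charged
* how much isomer of the product there is at 1.0 h, in percent of the substrate charged

- at the start none of coupling partner is dissolved
- reactions considered so far: substrate + coupling partner -> intermediate; intermediate -> target; target <-> isomer of the product; gas <-> coupling partner
- the reaction counts as stopped when no species that holds the substrate changes by six tenths of a point or more over the second half of the time

Between 5.00 min and 15.0 min the west run gained target plus isomer of the product at 51.3 mM/min, and over 1.0 h that pace came to 7.70 flask charges; I carried this number of charges deliverable in the time as the charge count. One charge then needed about 7.80 min, far less than the time asked. At 60.0 min the two runs read level, with target at 59.8% and 59.5%, so I committed the flask to about 59.6% target and 40.5% isomer of the product, brought to rest by consumption of its substrate, since the deliverable amount far exceeded the charge.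

The weak link was that this pace came from one run, the west run, with c(substrate) at 0.88 M. The south-east run, between 5.00 min and 10.0 min, gave 46.6 mM/min, close to the west pace on a smaller charge, so the count for the flask became 6.99 charges, and the deliverable amount still stood far above the one charge in the flask.

The forecast read: forward and back rates have come level, with 59.9% target and 40.1% isomer of the product, and its ground was this: “The mixture is at rest because target and isomer interconvert at equal rates.”

The flask answered: all of the substrate has reacted, with 59.5% target and 40.5% isomer of the product. Its substrate, the limiting reagent here, stood at 0% of the charge at 1.00 h. Half of the conversion reached at 1.0 h stood at 0.0724 h, where the charge count, taken up to that time, gives 0.557 of a charge.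

    substrate + coupling partner → intermediate (k = 0.189 /M/s)
    intermediate → target (k = 0.0110 /s)
    target ⇌ isomer of the product (K = 0.682, k = 0.00199 /s)
    gas ⇌ coupling partner, rate k4*(csat - [coupling partner]) (kL = 0.0104 /s)

For the same flask stopped at 15 min, the charge count gives 1.92 charges, so the deliverable amount stands above the one charge in that flask. That neighbour held 0.071% of its substrate, with 63.6% target and 35.4% isomer of the product.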